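**Overview**

1. Atoms are numbered C1 (alkyne CH) to C15 (methyl); ring A is the tetrahydrofuran O/C6–C9, ring B the tetrahydrofuran O/C10–C13, ring C the oxocane O/C7–C13. The retrosynthesis first removes the enyne (C1–C2 by Colvin homologation, C3=C4 by Wittig olefination), then cuts C10–Br and C7–O of ring C in one operation, and last cuts C7–C8 and C11–C12 (two chloroaldehyde aldol additions) together with the ring bonds C6–O and C13–O.
2. Enabling feature: the ring C oxygen (on C7 and C13) stands 1,4 to the bromine-bearing C10, so the C7–O and C10–Br bonds can both be traced to one trialkyloxonium ion whose oxygen carries C7, C10 and C13. That ion is what a 2,2'-linked bis-tetrahydrofuran (rings A and B joined C9–C10) gives when the ring B oxygen displaces a leaving group on C7.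
3. Forward order: ring B (C8–C15) is built and brominated first; the C4–C7 chloroaldehyde is added and ring A closed second; the cage ring O/C7–C10 then closes and merges with ring B into ring C; the C1–C3 enyne end is attached last.
4. Stereochemistry: C13 and C6 come from two organocatalytic α-chlorinations (each inverted once on ring closure). C12 and C7 come from 1,2-anti aldol additions (C12 inverted by the Appel reaction, C7 inverted by the Mitsunobu reaction and again by the oxonium closure). C10 and C9 come from 1,3-anti directed reductions (C10 inverted by bromide in the key step). The C3=C4 E geometry comes from the stabilised ylide.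

Key step: step 15

Remark: (2R,5R)-2,5-diphenylpyrrolidine is assumed to deliver the (S)-α-chloroaldehyde and its enantiomer the (R)-aldehyde; should the sense of induction be the reverse, the two catalysts are exchanged and nothing else changes.

**Route**

Step 1
Reactants: 1 butanal
Product: 2 (S)-2-chlorobutanal (C12–C15; kept as a CH2Cl2 solution)
Conditions: NCS, (2R,5R)-2,5-diphenylpyrrolidine (10 mol %), CH2Cl2, 0 °C to rt; pentane, filter; solution used directly
Reagents that add atoms: N-chlorosuccinimide, O=C1CCC(=O)N1Cl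
Why: Organocatalytic enamine α-chlorination, in which the C2-symmetric pyrrolidine shields one enamine face so that chlorine is delivered to give (S)-configured C13, and the volatile, configurationally labile aldehyde is never concentrated.

Step 2
Reactants: 3 3,3-dimethoxybutan-2-one; 2 (S)-2-chlorobutanal
Product: 5 (5R,6S)-6-chloro-5-hydroxy-2,2-dimethoxyoctan-3-one (anti chlorohydrin), via lithium enolate 4 (not isolated)
Conditions: 3, LiN(iPr)2, THF, −78 °C; then 2 in CH2Cl2, −78 °C; AcOH quench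
Reagents that add atoms: none
Why: Lithium enolate aldol addition in which 3 can enolise only at C11 and the α-chloroaldehyde reacts under Cornforth (polar Felkin–Anh) control, so the new C11–C12 bond is formed with the C12 hydroxyl 1,2-anti to the C13 chloride.

Step 3
Reactants: 5 (5R,6S)-6-chloro-5-hydroxy-2,2-dimethoxyoctan-3-one
Product: 6 (3R,5R,6S)-6-chloro-2,2-dimethoxyoctane-3,5-diol
Conditions: Me4NBH(OAc)3, MeCN/AcOH (1:1), −40 to −20 °C
Reagents that add atoms: none
Why: Evans–Saksena reduction, in which the C12 hydroxyl binds boron and hydride is delivered intramolecularly through a chair transition state to set C10 1,3-anti to C12, the ketal being inert to acetic acid at this temperature.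

Step 4
Reactants: 6 (3R,5R,6S)-6-chloro-2,2-dimethoxyoctane-3,5-diol
Product: 7 (2R,3R,5R)-5-(1,1-dimethoxyethyl)-2-ethyloxolan-3-ol (all-cis ring B alcohol)
Conditions: AgOTf, Ag2O, THF, rt, dark
Reagents that add atoms: none
Why: Silver-assisted intramolecular etherification (5-exo-tet) in which the C10 hydroxyl displaces the C13 chloride with inversion, turning the anti,anti-chlorodiol into the all-cis trisubstituted tetrahydrofuran while Ag2O takes up the acid so that the ketal survives.

Step 5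
Reactants: 7 (2R,3R,5R)-5-(1,1-dimethoxyethyl)-2-ethyloxolan-3-ol
Product: 8 (2R,3S,5R)-3-bromo-5-(1,1-dimethoxyethyl)-2-ethyloxolane
Conditions: CBr4, PPh3, 2,6-lutidine, toluene, 0 to 60 °C
Reagents that add atoms: carbon tetrabromide, BrC(Br)(Br)Br
Why: Appel reaction in which bromide displaces the C12 oxyphosphonium group from the unsubstituted lower face of the ring (SN2, inversion), placing bromine trans to both ring substituents while the lutidine keeps the ketal from acid.

Step 6
Reactants: 8 (2R,3S,5R)-3-bromo-5-(1,1-dimethoxyethyl)-2-ethyloxolane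
Product: 9 1-[(2R,4S,5R)-4-bromo-5-ethyloxolan-2-yl]ethan-1-one (ring B bromide methyl ketone)
Conditions: CF3CO2H, H2O, CH2Cl2, 0 °C
Reagents that add atoms: water, O
Why: Acid-catalysed ketal hydrolysis frees the C9 methyl ketone, the short exposure at 0 °C limiting enolisation toward C10 and the secondary bromide being stable to acid.

Step 7
Reactants: 10 butane-1,4-diol
Product: 11 4-hydroxybutyl 2,2-dimethylpropanoate
Conditions: pivaloyl chloride (0.3 equiv), pyridine, CH2Cl2, 0 °C
Reagents that add atoms: pivaloyl chloride, CC(C)(C)C(=O)Cl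
Why: Statistical monoacylation of the symmetrical diol used in excess, the pivalate being chosen because its alkoxy oxygen is not nucleophilic and the ester withstands enolates, acid and Mitsunobu conditions.

Step 8
Reactants: 11 4-hydroxybutyl 2,2-dimethylpropanoate
Product: 12 4-oxobutyl 2,2-dimethylpropanoate
Conditions: TEMPO (10 mol %), PhI(OAc)2, CH2Cl2, rt
Reagents that add atoms: none
Why: Nitroxyl-catalysed alcohol oxidation with PhI(OAc)2 as terminal oxidant stops at the aldehyde and leaves the ester untouched.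

Step 9
Reactants: 12 4-oxobutyl 2,2-dimethylpropanoate
Product: 13 (3R)-3-chloro-4-oxobutyl 2,2-dimethylpropanoate (C4–C7 chloroaldehyde)
Conditions: NCS, (2S,5S)-2,5-diphenylpyrrolidine (10 mol %), CH2Cl2, 0 °C to rt; used crude
Reagents that add atoms: N-chlorosuccinimide, O=C1CCC(=O)N1Cl
Why: Organocatalytic enamine α-chlorination with the enantiomeric catalyst sets C6 as (R), and the crude aldehyde is used at once because α-chloroaldehydes racemise on silica.

Step 10
Reactants: 9 1-[(2R,4S,5R)-4-bromo-5-ethyloxolan-2-yl]ethan-1-one; 13 (3R)-3-chloro-4-oxobutyl 2,2-dimethylpropanoate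
Product: 15 (3R,4S)-6-[(2R,4S,5R)-4-bromo-5-ethyloxolan-2-yl]-3-chloro-4-hydroxy-6-oxohexyl 2,2-dimethylpropanoate, via lithium enolate 14 (not isolated)
Conditions: 9, LiN(iPr)2, THF, −78 °C; then 13, −78 °C; AcOH quench
Reagents that add atoms: none
Why: Kinetic lithium enolate aldol addition in which the methyl group C8 is deprotonated faster than the α-alkoxy methine C10 and the α-chloroaldehyde reacts under Cornforth control, forming the C7–C8 bond with C7 1,2-anti to the C6 chloride while the secondary bromide and the hindered ester stay inert at −78 °C.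

Step 11
Reactants: 15 (3R,4S)-6-[(2R,4S,5R)-4-bromo-5-ethyloxolan-2-yl]-3-chloro-4-hydroxy-6-oxohexyl 2,2-dimethylpropanoate
Product: 16 (3R,4S,6S)-6-[(2R,4S,5R)-4-bromo-5-ethyloxolan-2-yl]-3-chloro-4,6-dihydroxyhexyl 2,2-dimethylpropanoate
Conditions: Me4NBH(OAc)3, MeCN/AcOH (1:1), −40 to −20 °C
Reagents that add atoms: none
Why: Evans–Saksena hydroxyl-directed reduction sets C9 1,3-anti to C7 by intramolecular hydride delivery, largely independent of the adjacent C10 centre, and the ester and both halides are inert to the acetoxyborohydride.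

Step 12
Reactants: 16 (3R,4S,6S)-6-[(2R,4S,5R)-4-bromo-5-ethyloxolan-2-yl]-3-chloro-4,6-dihydroxyhexyl 2,2-dimethylpropanoate
Product: 17 2-[(2S,3S,5S)-5-[(2R,4S,5R)-4-bromo-5-ethyloxolan-2-yl]-3-hydroxyoxolan-2-yl]ethyl 2,2-dimethylpropanoate (all-cis ring A)
Conditions: MeOH, 120 °C (sealed tube, microwave), stopped at full conversion
Reagents that add atoms: none
Why: Thermal chlorohydrin etherification (5-exo-tet) in which the C9 hydroxyl displaces the C6 chloride with inversion to give the all-cis ring A, closure to an unstrained tetrahydrofuran being expected to outrun attack of the same hydroxyl on the C12 bromide, which would need a strained bicyclo[2.2.1] transition state.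

Step 13
Reactants: 17 2-[(2S,3S,5S)-5-[(2R,4S,5R)-4-bromo-5-ethyloxolan-2-yl]-3-hydroxyoxolan-2-yl]ethyl 2,2-dimethylpropanoate
Product: 18 (2S,3R,5S)-5-[(2R,4S,5R)-4-bromo-5-ethyloxolan-2-yl]-2-[2-(2,2-dimethylpropanoyloxy)ethyl]oxolan-3-yl 4-nitrobenzoate
Conditions: 4-nitrobenzoic acid, PPh3, iPrO2CN=NCO2iPr, toluene, 0 °C to rt
Reagents that add atoms: 4-nitrobenzoic acid, O=C(O)c1ccc(cc1)[N+](=O)[O-]
Why: Mitsunobu reaction with the acidic carboxylic acid suited to hindered secondary alcohols inverts C7 by attack on the face free of substituents, and the ring B oxygen cannot participate because it sits on the side of the leaving group.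

Step 14
Reactants: 18 (2S,3R,5S)-5-[(2R,4S,5R)-4-bromo-5-ethyloxolan-2-yl]-2-[2-(2,2-dimethylpropanoyloxy)ethyl]oxolan-3-yl 4-nitrobenzoate
Product: 19 2-[(2S,3R,5S)-5-[(2R,4S,5R)-4-bromo-5-ethyloxolan-2-yl]-3-hydroxyoxolan-2-yl]ethyl 2,2-dimethylpropanoate (key precursor; C7 hydroxyl trans to ring B)
Conditions: K2CO3, MeOH, 0 °C
Reagents that add atoms: none
Why: Base-catalysed transesterification cleaves the electron-poor 4-nitrobenzoate far faster than the hindered pivalate, freeing the C7 alcohol without loss of the primary ester.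

Step 15
Reactants: 19 2-[(2S,3R,5S)-5-[(2R,4S,5R)-4-bromo-5-ethyloxolan-2-yl]-3-hydroxyoxolan-2-yl]ethyl 2,2-dimethylpropanoate
Product: 22 2-[(1S,3R,4S,6S,7S,9S)-4,6-dibromo-3-ethyl-2,8-dioxabicyclo[5.2.1]decan-9-yl]ethyl 2,2-dimethylpropanoate, via C7 triflate 20 (not isolated), via tricyclic oxonium triflate 21 (not isolated)
Conditions: Tf2O, 2,6-di-tert-butyl-4-methylpyridine, CH2Cl2, −78 to −30 °C; then Bu4NBr, −78 to 0 °C
Reagents that add atoms: tetrabutylammonium bromide, CCCC[N+](CCCC)(CCCC)CCCC.[Br-]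
Why: The C7 alcohol is triflated at −78 °C, and on warming the ring B oxygen, held by the C9–C10 bond on the face of ring A opposite the triflate, displaces it from the rear (5-exo-tet, inversion at C7) and closes the five-membered cage ring O–C7–C8–C9–C10, giving a trialkyloxonium ion with oxygen on C7, C10 and C13 (a 2,5-dioxabicyclo[2.2.1]heptane fused to ring B). Bromide then attacks C10 anti to the C10–O bond (SN2, inversion at C10), and because that bond is shared by the cage ring and ring B its scission merges the two into the eight-membered ring C, which therefore arises by ring enlargement and not by end-to-end closure. The closest known reaction type is the ring expansion of tetrahydrofurans through bicyclic or tricyclic oxonium ions that are generated by neighbouring ether participation at a sulfonate, halide or bromonium ion and opened by halide, as used for oxocane bromoethers. Both new stereocentres are dictated by the substrate: C7 by the configuration installed in the Mitsunobu step and C10 by the directed reduction of step 3, each inverted once in a stereospecific displacement. The step needs bromide to open the ion at C10 and not at C7 or C13, and the argument for this is that opening at C13 would leave the strained cage intact and is hindered by the ethyl group and the C12 bromine, that attack at C7 must flatten a carbon held in ring A, and that C10 is tied to the cage by one bond only so that its opening releases the cage strain. Chemoselectivity rests on the triflate being the only group that ionises below 0 °C (the C12 bromide is inert without a halophile), on the non-nucleophilic alkoxy oxygen of the pivalate, and on a pyridine base too hindered to attack the ion.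

Step 16
Reactants: 22 2-[(1S,3R,4S,6S,7S,9S)-4,6-dibromo-3-ethyl-2,8-dioxabicyclo[5.2.1]decan-9-yl]ethyl 2,2-dimethylpropanoate
Product: 23 2-[(1S,3R,4S,6S,7S,9S)-4,6-dibromo-3-ethyl-2,8-dioxabicyclo[5.2.1]decan-9-yl]ethan-1-ol
Conditions: iBu2AlH, CH2Cl2, −78 °C; aqueous potassium sodium tartrate
Reagents that add atoms: none
Why: Reductive ester cleavage with the aluminium hydride at −78 °C frees the C4 alcohol, secondary alkyl bromides and ethers being inert to the reagent at this temperature.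

Step 17
Reactants: 23 2-[(1S,3R,4S,6S,7S,9S)-4,6-dibromo-3-ethyl-2,8-dioxabicyclo[5.2.1]decan-9-yl]ethan-1-ol
Product: 24 2-[(1S,3R,4S,6S,7S,9S)-4,6-dibromo-3-ethyl-2,8-dioxabicyclo[5.2.1]decan-9-yl]acetaldehyde
Conditions: Dess–Martin periodinane, NaHCO3, CH2Cl2, 0 °C to rt; used crude
Reagents that add atoms: none
Why: Dess–Martin oxidation under buffered, non-basic conditions should give the β-alkoxy aldehyde without β-elimination of the ring A oxygen.

Step 18
Reactants: 24 2-[(1S,3R,4S,6S,7S,9S)-4,6-dibromo-3-ethyl-2,8-dioxabicyclo[5.2.1]decan-9-yl]acetaldehyde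
Product: 25 (2E)-4-[(1S,3R,4S,6S,7S,9S)-4,6-dibromo-3-ethyl-2,8-dioxabicyclo[5.2.1]decan-9-yl]but-2-enal
Conditions: Ph3P=CHCHO (1.3 equiv), toluene, 60 °C
Reagents that add atoms: (triphenylphosphoranylidene)acetaldehyde, O=CC=P(c1ccccc1)(c1ccccc1)c1ccccc1
Why: Wittig reaction with the stabilised formylmethylene ylide adds C2 and C3 and gives the E-enal, the conjugated product being less electrophilic than the starting aldehyde so that a small excess of ylide limits a second homologation.

Step 19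
Reactants: 25 (2E)-4-[(1S,3R,4S,6S,7S,9S)-4,6-dibromo-3-ethyl-2,8-dioxabicyclo[5.2.1]decan-9-yl]but-2-enal
Product: 26 (1S,3R,4S,6S,7S,9S)-4,6-dibromo-3-ethyl-9-[(2E)-pent-2-en-4-yn-1-yl]-2,8-dioxabicyclo[5.2.1]decane (target)
Conditions: Me3SiCHN2, LiN(iPr)2, THF, −78 °C; then 25, −78 to 0 °C
Reagents that add atoms: trimethylsilyldiazomethane, C[Si](C)(C)C=[N+]=[N-]
Why: Colvin homologation in which lithiated trimethylsilyldiazomethane adds 1,2 to the enal, Peterson-type loss of silanolate gives a diazoalkene, and the derived alkylidene carbene undergoes 1,2-hydrogen shift to the terminal alkyne (C1) without disturbing the E alkene or the bromides.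

**Compound list**

1 | butanal | CCCC=O | starting material
2 | (S)-2-chlorobutanal | O=C[C@H](CC)Cl | intermediate
3 | 3,3-dimethoxybutan-2-one | CC(=O)C(C)(OC)OC | starting material
4 | lithium 3,3-dimethoxybut-1-en-2-olate (lithium enolate of 3) | [Li]OC(=C)C(C)(OC)OC | intermediate
5 | (5R,6S)-6-chloro-5-hydroxy-2,2-dimethoxyoctan-3-one | CC(OC)(OC)C(=O)C[C@@H](O)[C@@H](Cl)CC | intermediate
6 | (3R,5R,6S)-6-chloro-2,2-dimethoxyoctane-3,5-diol | CC(OC)(OC)[C@H](O)C[C@@H](O)[C@@H](Cl)CC | intermediate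
7 | (2R,3R,5R)-5-(1,1-dimethoxyethyl)-2-ethyloxolan-3-ol | CC(OC)(OC)[C@H]1C[C@@H](O)[C@@H](CC)O1 | intermediate
8 | (2R,3S,5R)-3-bromo-5-(1,1-dimethoxyethyl)-2-ethyloxolane | CC(OC)(OC)[C@H]1C[C@H](Br)[C@@H](CC)O1 | intermediate
9 | 1-[(2R,4S,5R)-4-bromo-5-ethyloxolan-2-yl]ethan-1-one | CC(=O)[C@H]1C[C@H](Br)[C@@H](CC)O1 | intermediate
10 | butane-1,4-diol | OCCCCO | starting material
11 | 4-hydroxybutyl 2,2-dimethylpropanoate | OCCCCOC(=O)C(C)(C)C | intermediate
12 | 4-oxobutyl 2,2-dimethylpropanoate | O=CCCCOC(=O)C(C)(C)C | intermediate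
13 | (3R)-3-chloro-4-oxobutyl 2,2-dimethylpropanoate | CC(C)(C)C(=O)OCC[C@@H](Cl)C=O | intermediate
14 | lithium enolate of 9 (lithium 1-[(2R,4S,5R)-4-bromo-5-ethyloxolan-2-yl]ethen-1-olate) | [Li]OC(=C)[C@H]1C[C@H](Br)[C@@H](CC)O1 | intermediate
15 | (3R,4S)-6-[(2R,4S,5R)-4-bromo-5-ethyloxolan-2-yl]-3-chloro-4-hydroxy-6-oxohexyl 2,2-dimethylpropanoate | CC(C)(C)C(=O)OCC[C@@H](Cl)[C@@H](O)CC(=O)[C@H]1C[C@H](Br)[C@@H](CC)O1 | intermediate
16 | (3R,4S,6S)-6-[(2R,4S,5R)-4-bromo-5-ethyloxolan-2-yl]-3-chloro-4,6-dihydroxyhexyl 2,2-dimethylpropanoate | CC(C)(C)C(=O)OCC[C@@H](Cl)[C@@H](O)C[C@H](O)[C@H]1C[C@H](Br)[C@@H](CC)O1 | intermediate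
17 | 2-[(2S,3S,5S)-5-[(2R,4S,5R)-4-bromo-5-ethyloxolan-2-yl]-3-hydroxyoxolan-2-yl]ethyl 2,2-dimethylpropanoate | CC(C)(C)C(=O)OCC[C@@H]1O[C@@H](C[C@@H]1O)[C@H]2C[C@H](Br)[C@@H](CC)O2 | intermediate
18 | (2S,3R,5S)-5-[(2R,4S,5R)-4-bromo-5-ethyloxolan-2-yl]-2-[2-(2,2-dimethylpropanoyloxy)ethyl]oxolan-3-yl 4-nitrobenzoate | CC(C)(C)C(=O)OCC[C@@H]1O[C@@H](C[C@H]1OC(=O)c3ccc(cc3)[N+](=O)[O-])[C@H]2C[C@H](Br)[C@@H](CC)O2 | intermediate
19 | 2-[(2S,3R,5S)-5-[(2R,4S,5R)-4-bromo-5-ethyloxolan-2-yl]-3-hydroxyoxolan-2-yl]ethyl 2,2-dimethylpropanoate | CC(C)(C)C(=O)OCC[C@@H]1O[C@@H](C[C@H]1O)[C@H]2C[C@H](Br)[C@@H](CC)O2 | intermediate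
20 | C7 trifluoromethanesulfonate of 19 | CC(C)(C)C(=O)OCC[C@@H]1O[C@@H](C[C@H]1OS(=O)(=O)C(F)(F)F)[C@H]2C[C@H](Br)[C@@H](CC)O2 | intermediate
21 | tricyclic oxonium triflate (oxygen bonded to C7, C10 and C13; 2,5-dioxabicyclo[2.2.1]heptane fused to ring B) | CC(C)(C)C(=O)OCC[C@@H]1O[C@H]2C[C@@H]1[O+]3[C@@H]2C[C@H](Br)[C@H]3CC.[O-]S(=O)(=O)C(F)(F)F | intermediate
22 | 2-[(1S,3R,4S,6S,7S,9S)-4,6-dibromo-3-ethyl-2,8-dioxabicyclo[5.2.1]decan-9-yl]ethyl 2,2-dimethylpropanoate | CC(C)(C)C(=O)OCC[C@@H]1O[C@H]2C[C@@H]1O[C@H](CC)[C@@H](Br)C[C@@H]2Br | intermediate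
23 | 2-[(1S,3R,4S,6S,7S,9S)-4,6-dibromo-3-ethyl-2,8-dioxabicyclo[5.2.1]decan-9-yl]ethan-1-ol | OCC[C@@H]1O[C@H]2C[C@@H]1O[C@H](CC)[C@@H](Br)C[C@@H]2Br | intermediate
24 | 2-[(1S,3R,4S,6S,7S,9S)-4,6-dibromo-3-ethyl-2,8-dioxabicyclo[5.2.1]decan-9-yl]acetaldehyde | O=CC[C@@H]1O[C@H]2C[C@@H]1O[C@H](CC)[C@@H](Br)C[C@@H]2Br | intermediate
25 | (2E)-4-[(1S,3R,4S,6S,7S,9S)-4,6-dibromo-3-ethyl-2,8-dioxabicyclo[5.2.1]decan-9-yl]but-2-enal | O=C/C=C/C[C@@H]1O[C@H]2C[C@@H]1O[C@H](CC)[C@@H](Br)C[C@@H]2Br | intermediate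
26 | (1S,3R,4S,6S,7S,9S)-4,6-dibromo-3-ethyl-9-[(2E)-pent-2-en-4-yn-1-yl]-2,8-dioxabicyclo[5.2.1]decane | C#C/C=C/C[C@@H]1O[C@H]2C[C@@H]1O[C@H](CC)[C@@H](Br)C[C@@H]2Br | target

**Step count**

Total: 19 steps. Longest linear sequence: 16 steps (steps 1–6, then 10–19, from butanal); the C4–C7 branch (steps 7–9) joins at step 10.

**Steps most likely to fail**

1. Step 15. Once the oxonium ion has formed, bromide may partition between its three α-carbons: return to C7 gives a bis-tetrahydrofuran bromide that cannot be fed back, and opening at C13 gives a cage product. Triflate may also add back and erode the configuration at C10. The fallback sets out from 19 and comes back at 22; it ends the ring merger with water and brings in the C10 bromine afterwards by a classical displacement.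
   - Ion 21 is generated from 19 as in step 15 and quenched with aqueous NaHCO3 in MeCN. Attack of water at C7 regenerates alcohol 19 itself (same trans configuration), which is recovered and resubmitted.
   - Attack at C10 gives the ring-enlarged alcohol 2-[(1S,3R,4S,6S,7S,9S)-4-bromo-3-ethyl-6-hydroxy-2,8-dioxabicyclo[5.2.1]decan-9-yl]ethyl 2,2-dimethylpropanoate F1.
   - F1 is not activated directly, because a leaving group on this face of C10 would be expelled again by the transannular ring oxygen.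
   - Dess–Martin oxidation gives the ketone 2-[(1S,3R,4S,7S,9S)-4-bromo-3-ethyl-6-oxo-2,8-dioxabicyclo[5.2.1]decan-9-yl]ethyl 2,2-dimethylpropanoate F2, used at once.
   - LiBH(sBu)3 at −78 °C should add hydride from the outer face to give the epimeric alcohol 2-[(1S,3R,4S,6R,7S,9S)-4-bromo-3-ethyl-6-hydroxy-2,8-dioxabicyclo[5.2.1]decan-9-yl]ethyl 2,2-dimethylpropanoate F3.
   - The triflate of F3 (Tf2O, pyridine), in which the ring oxygen lies on the side of the leaving group and cannot participate, is displaced by Bu4NBr with inversion to give 22.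

2. Step 12. During the heating the C12 bromide may be lost, either by displacement by the C9 hydroxyl of 16 or, once ring A exists, by participation of the ring A oxygen; the hydrogen chloride released may also begin to methanolyse the pivalate. The fallback sets out from 7 and comes back at 18; it closes ring A before any bromide is present, so that the mild silver conditions of step 4 can be used.
   - The C12 hydroxyl of 7 is silylated (tBuPh2SiCl, imidazole, DMF) to give tert-butyl{[(2R,3R,5R)-5-(1,1-dimethoxyethyl)-2-ethyloxolan-3-yl]oxy}diphenylsilane F4.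
   - Ketal hydrolysis as in step 6 gives 1-[(2R,4R,5R)-4-{[tert-butyl(diphenyl)silyl]oxy}-5-ethyloxolan-2-yl]ethan-1-one F5.
   - Aldol addition of its lithium enolate to 13 as in step 10 gives the anti chlorohydrin (3R,4S)-6-[(2R,4R,5R)-4-{[tert-butyl(diphenyl)silyl]oxy}-5-ethyloxolan-2-yl]-3-chloro-4-hydroxy-6-oxohexyl 2,2-dimethylpropanoate F6.
   - Me4NBH(OAc)3 gives the anti diol (3R,4S,6S)-6-[(2R,4R,5R)-4-{[tert-butyl(diphenyl)silyl]oxy}-5-ethyloxolan-2-yl]-3-chloro-4,6-dihydroxyhexyl 2,2-dimethylpropanoate F7.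
   - AgOTf and Ag2O in THF at rt close ring A to the all-cis alcohol 2-[(2S,3S,5S)-5-[(2R,4R,5R)-4-{[tert-butyl(diphenyl)silyl]oxy}-5-ethyloxolan-2-yl]-3-hydroxyoxolan-2-yl]ethyl 2,2-dimethylpropanoate F8.
   - Mitsunobu inversion at C7 with 4-nitrobenzoic acid gives (2S,3R,5S)-5-[(2R,4R,5R)-4-{[tert-butyl(diphenyl)silyl]oxy}-5-ethyloxolan-2-yl]-2-[2-(2,2-dimethylpropanoyloxy)ethyl]oxolan-3-yl 4-nitrobenzoate F9.
   - HF·pyridine removes the silyl group to give (2S,3R,5S)-5-[(2R,4R,5R)-5-ethyl-4-hydroxyoxolan-2-yl]-2-[2-(2,2-dimethylpropanoyloxy)ethyl]oxolan-3-yl 4-nitrobenzoate F10.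
   - The Appel reaction (CBr4, PPh3) then installs the C12 bromide with inversion and gives 18; the ring A oxygen lies on the side of the leaving group and cannot interfere.

3. Step 18. The basic ylide may trigger β-elimination of the ring A oxygen from the β-alkoxy aldehyde, and the enal formed may be homologated a second time. The fallback sets out from 24 and comes back at 26; it builds the enyne without an enal and without a basic carbon nucleophile.
   - Takai olefination of 24 (CrCl2, divalent chromium, with CHI3 in THF at 0 °C) gives the vinyl iodide (1S,3R,4S,6S,7S,9S)-4,6-dibromo-3-ethyl-9-[(2E)-3-iodoprop-2-en-1-yl]-2,8-dioxabicyclo[5.2.1]decane F11.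
   - Sonogashira coupling with trimethylsilylacetylene (Pd(PPh3)4, zerovalent palladium, with CuI and Et3N) gives the silyl enyne trimethyl{(3E)-5-[(1S,3R,4S,6S,7S,9S)-4,6-dibromo-3-ethyl-2,8-dioxabicyclo[5.2.1]decan-9-yl]pent-3-en-1-yn-1-yl}silane F12.
   - K2CO3 in MeOH removes the silyl group to give 26.

Further compounds
F1 | step 15 | 2-[(1S,3R,4S,6S,7S,9S)-4-bromo-3-ethyl-6-hydroxy-2,8-dioxabicyclo[5.2.1]decan-9-yl]ethyl 2,2-dimethylpropanoate | CC(C)(C)C(=O)OCC[C@@H]1O[C@H]2C[C@@H]1O[C@H](CC)[C@@H](Br)C[C@@H]2O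
F2 | step 15 | 2-[(1S,3R,4S,7S,9S)-4-bromo-3-ethyl-6-oxo-2,8-dioxabicyclo[5.2.1]decan-9-yl]ethyl 2,2-dimethylpropanoate | CC(C)(C)C(=O)OCC[C@@H]1O[C@H]2C[C@@H]1O[C@H](CC)[C@@H](Br)CC2=O
F3 | step 15 | 2-[(1S,3R,4S,6R,7S,9S)-4-bromo-3-ethyl-6-hydroxy-2,8-dioxabicyclo[5.2.1]decan-9-yl]ethyl 2,2-dimethylpropanoate | CC(C)(C)C(=O)OCC[C@@H]1O[C@H]2C[C@@H]1O[C@H](CC)[C@@H](Br)C[C@H]2O
F4 | step 12 | tert-butyl{[(2R,3R,5R)-5-(1,1-dimethoxyethyl)-2-ethyloxolan-3-yl]oxy}diphenylsilane | CC(OC)(OC)[C@H]1C[C@@H](O[Si](c2ccccc2)(c2ccccc2)C(C)(C)C)[C@@H](CC)O1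
F5 | step 12 | 1-[(2R,4R,5R)-4-{[tert-butyl(diphenyl)silyl]oxy}-5-ethyloxolan-2-yl]ethan-1-one | CC(=O)[C@H]1C[C@@H](O[Si](c2ccccc2)(c2ccccc2)C(C)(C)C)[C@@H](CC)O1
F6 | step 12 | (3R,4S)-6-[(2R,4R,5R)-4-{[tert-butyl(diphenyl)silyl]oxy}-5-ethyloxolan-2-yl]-3-chloro-4-hydroxy-6-oxohexyl 2,2-dimethylpropanoate | CC(C)(C)C(=O)OCC[C@@H](Cl)[C@@H](O)CC(=O)[C@H]1C[C@@H](O[Si](c2ccccc2)(c2ccccc2)C(C)(C)C)[C@@H](CC)O1
F7 | step 12 | (3R,4S,6S)-6-[(2R,4R,5R)-4-{[tert-butyl(diphenyl)silyl]oxy}-5-ethyloxolan-2-yl]-3-chloro-4,6-dihydroxyhexyl 2,2-dimethylpropanoate | CC(C)(C)C(=O)OCC[C@@H](Cl)[C@@H](O)C[C@H](O)[C@H]1C[C@@H](O[Si](c2ccccc2)(c2ccccc2)C(C)(C)C)[C@@H](CC)O1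
F8 | step 12 | 2-[(2S,3S,5S)-5-[(2R,4R,5R)-4-{[tert-butyl(diphenyl)silyl]oxy}-5-ethyloxolan-2-yl]-3-hydroxyoxolan-2-yl]ethyl 2,2-dimethylpropanoate | CC(C)(C)C(=O)OCC[C@@H]1O[C@@H](C[C@@H]1O)[C@H]2C[C@@H](O[Si](c3ccccc3)(c3ccccc3)C(C)(C)C)[C@@H](CC)O2
F9 | step 12 | (2S,3R,5S)-5-[(2R,4R,5R)-4-{[tert-butyl(diphenyl)silyl]oxy}-5-ethyloxolan-2-yl]-2-[2-(2,2-dimethylpropanoyloxy)ethyl]oxolan-3-yl 4-nitrobenzoate | CC(C)(C)C(=O)OCC[C@@H]1O[C@@H](C[C@H]1OC(=O)c3ccc(cc3)[N+](=O)[O-])[C@H]2C[C@@H](O[Si](c3ccccc3)(c3ccccc3)C(C)(C)C)[C@@H](CC)O2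
F10 | step 12 | (2S,3R,5S)-5-[(2R,4R,5R)-5-ethyl-4-hydroxyoxolan-2-yl]-2-[2-(2,2-dimethylpropanoyloxy)ethyl]oxolan-3-yl 4-nitrobenzoate | CC(C)(C)C(=O)OCC[C@@H]1O[C@@H](C[C@H]1OC(=O)c3ccc(cc3)[N+](=O)[O-])[C@H]2C[C@@H](O)[C@@H](CC)O2
F11 | step 18 | (1S,3R,4S,6S,7S,9S)-4,6-dibromo-3-ethyl-9-[(2E)-3-iodoprop-2-en-1-yl]-2,8-dioxabicyclo[5.2.1]decane | I/C=C/C[C@@H]1O[C@H]2C[C@@H]1O[C@H](CC)[C@@H](Br)C[C@@H]2Br
F12 | step 18 | trimethyl{(3E)-5-[(1S,3R,4S,6S,7S,9S)-4,6-dibromo-3-ethyl-2,8-dioxabicyclo[5.2.1]decan-9-yl]pent-3-en-1-yn-1-yl}silane | C[Si](C)(C)C#C/C=C/C[C@@H]1O[C@H]2C[C@@H]1O[C@H](CC)[C@@H](Br)C[C@@H]2Br
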